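**Remarks on the chemistry.** Flavan numbering is used throughout: O1, C2, C3, C4, C4a, C5 to C8, C8a; ring A is the benzo ring, ring C the pyran ring, ring B the 4-methoxyphenyl group, and C1'' is the prenyl CH2. The α-chloro ketone 11 is used instead of its bromo analogue, because an α-bromo ketone would be displaced by formate under transfer-hydrogenation conditions.

## Analysis of the target

Target 18 is a flavan, a 3,4-dihydro-2H-chromene in which ring A is fused to ring C and C2 carries ring B. Ring A is pentasubstituted: methoxy groups at C5 and C7, the prenyl group at C6 between them, the ether oxygen at C8a and the C4 methylene at C4a, so only C8 keeps a hydrogen. The single stereocentre is C2, of (S) configuration (O1 > ring B > C3, hydrogen to the rear, counter-clockwise). C2 is a benzylic ether carbon activated by O1 and by the para-methoxy group of ring B, so it ionises easily under Brønsted or Lewis acid. The prenyl alkene rules out hydrogenation, hydrogenolysis, strong acid and electrophilic oxidants. The hard points are therefore the regiochemistry of a crowded arene, an isolated and labile stereocentre with no neighbouring handle, and the need to reach C3 and C4 as plain methylenes without reducing the alkene. The strategy rests on the C3–C4 bond. C4 sits on C4a between the C5 methoxy group and the C8a oxygen, which is where an ortho-formyl group of a phenol sits; C3 is the carbon next to the carbinol C2, which is the terminal carbon of an aryl epoxide. Both carbons are natural electrophiles, so one of them must react with reversed polarity.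

## Retrosynthetic reasoning

**O1–C2 (18 to 17).** The pyran ring is opened at the O1–C2 bond to give phenol alcohol 17. This is done last because the labile benzylic ether then meets no further reagent. The forward reaction is an intramolecular Mitsunobu etherification, which inverts C2, so 17 must carry the (R) carbinol.

**C4–S and O–Si (17 to 16 to 15).** The C4 methylene of 17 is traced back to a dithioacetal carbon and the phenol to its triisopropylsilyl ether, which leads to 15. The gain is that C4 never carries oxygen, so no ketone has to be deoxygenated in the presence of the prenyl group. Forward, a radical tin hydride reduction must cleave both benzylic C–S bonds without touching the alkene, and fluoride must then free the phenol.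

**C3–C4 (15 to 10 and 13, through 14).** This is the central cut. It divides the molecule into a ring A fragment and a ring B fragment of similar size and places the stereocentre in the small, easily made epoxide 13. The bond is cut here rather than at C2–C3 or C4–C4a because only this cut gives two fragments that are each a functionalised commodity arene. Forward, the lithiated dithiane 14, made from 10, must open 13 at its CH2 terminus only, leaving the carbinol carbon untouched.

**Epoxide C–O and carbinol C–H (13 to 12 to 11).** Epoxide 13 comes from chlorohydrin 12 by closure on the primary carbon, and 12 from the prochiral ketone 11 by enantioselective reduction. The stereocentre of the whole synthesis is thus set in one catalytic step on a simple substrate.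

**Si–O and C–S (10 to 9 to 7 and 8).** The silyl ether of 10 is removed to give phenol 9, and the dithiane of 9 is traced to salicylaldehyde 7 and dithiol 8. The silyl group is needed because a free phenol would consume base and blunt the carbanion in the key step.

**C4a–C4 (7 to 6).** The formyl carbon is removed to give the symmetric phenol 6. Both positions ortho to the hydroxyl of 6 are equivalent and the para position is blocked by the prenyl group, so an ortho-selective formylation can give only one product.

**C8a–O (6 to 5 to 4).** The phenol oxygen is traced to a boronate and then to a C–H bond. In 4 the position para to the prenyl group is the only ring C–H without an ortho substituent, so a sterically governed iridium-catalysed borylation should address it alone. Electrophilic substitution would go to the wrong carbon.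

**C6–C1'' (4 to 1 and 2, through 3).** The prenyl group is cut off to give the arene 1 and the allylic bromide 2. The position between two methoxy groups is the most acidic C–H of 1, so lithiation to 3 fixes the regiochemistry of the prenyl group at the start.

## Alternatives that were turned down

**Alternative 1:** Here ring A itself is disconnected.
- Disconnection and key step: the product would be phenol A1, 2-[(3R)-3-(tert-butyldimethylsilyloxy)-3-(4-methoxyphenyl)propyl]-3,5-dimethoxy-4-(3-methylbut-2-en-1-yl)phenol. It would arise from cyclobutenone A2, 3-methoxy-2-(3-methylbut-2-en-1-yl)cyclobut-2-en-1-one, and the chain-bearing ynol ether A3, tert-butyl{[(1R)-5-methoxy-1-(4-methoxyphenyl)pent-4-yn-1-yl]oxy}dimethylsilane. Heating opens A2 to a vinylketene, which adds [2+2] to A3; a second 4π opening and a 6π closure then form C8a–C4a, C5–C6 and C8–C8a (Danheiser benzannulation).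
- For it: every substituent position on ring A is fixed by the pericyclic sequence, since the ketene carbon bonds to the alkyne carbon remote from the methoxy group. A1 is the silyl-protected analogue of 17, and no sulfur or tin is needed. On regiochemical certainty for ring A it is stronger than the chosen route, which depends on a borylation and a formylation being selective.
- Against it: neither A2 nor A3 is commercial. A2 is a 4-unsubstituted 3-alkoxycyclobutenone carrying an allylic side chain, and A3 needs its own asymmetric reduction, protection and ynol ether construction from volatile methoxyacetylene. The thermal cascade would have to tolerate the prenyl group and a silylated anisyl carbinol.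
- Comparison: the overall count would be no lower, and the uncertain material would have to be made twice over before the key step could be tried. The chosen route builds on commodity arenes and keeps its risk in one step.

**Alternative 2:** The only bond cut is C6–C1''.
- Disconnection and key step: the product would be (2S)-6-prenylnaringenin A4, made from (2S)-naringenin A5 and dimethylallyl diphosphate A6 by an aromatic prenyltransferase of the dimethylallyltryptophan synthase family.
- For it: one bond, no protecting groups, and C2 supplied by the substrate. On step economy up to the carbon skeleton it is clearly stronger.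
- Against it: the enzyme must distinguish C6 from C8 and from the phenol oxygens, and it needs A6 in stoichiometric amount, which limits scale. A4 is still far from 18. Three phenols must be methylated, and the C5 hydroxyl is chelated to the C4 carbonyl and reacts only under forcing base, which opens the flavanone by retro-oxa-Michael reaction to the chalcone and erases C2. The C4 carbonyl must then be removed completely. Acid and hydride would protonate the prenyl alkene and ionise the benzylic C–O bonds, and hydrogenolysis would saturate the alkene.
- Comparison: the chosen route is longer to the skeleton but never carries oxygen at C4 and exposes C2 only to neutral or basic reagents.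

**Alternative 3:** Ring C is disconnected at O1–C8a and C4–C4a.
- Disconnection and key step: the product would be flavanone A7, (2S)-5,7,4'-trimethoxy-6-prenylflavanone. Fluoride would convert silyl triflate A8, 3,5-dimethoxy-4-(3-methylbut-2-en-1-yl)-2-(trimethylsilyl)phenyl trifluoromethanesulfonate, into aryne A10, 1,2-didehydro-3,5-dimethoxy-4-(3-methylbut-2-en-1-yl)benzene. The alkoxide of hydroxy ester A9, methyl (3S)-3-hydroxy-3-(4-methoxyphenyl)propanoate, would add at C8a, and the resulting C4a aryl anion would acylate on the ester.
- For it: two bonds and ring C form in one step. The C5 methoxy group should direct the alkoxide to the remote aryne carbon C8a, as required. C2 is carried in with retention, with no substitution at the anisyl carbon; on this point it is stronger than the Mitsunobu closure of the chosen route.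
- Against it: A8 needs several steps from phenol 6 (ortho-halogenation, silyl transfer to carbon, triflation). The alkoxide of A9 is prone to retro-aldol cleavage and to elimination to the cinnamate. The basic fluoride medium can equilibrate A7 with its chalcone and racemise C2. The C4 carbonyl must again be removed in the presence of the prenyl group.
- Comparison: the chosen route offers C4 directly as a methylene and a stereocentre that is not exposed to base-mediated ring opening.

Key step: step 9

## Route

**Step 1**
Reactants: 1 1,3-dimethoxybenzene; 2 prenyl bromide (1-bromo-3-methylbut-2-ene)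
Product: 4 1,3-dimethoxy-2-(3-methylbut-2-en-1-yl)benzene, via 2,6-dimethoxyphenyllithium 3 (not isolated)
Conditions: n-BuLi (1.1 equiv), THF, 0 °C → rt, 2 h; then 2 (1.2 equiv), 0 °C → rt
Reagents that add atoms: none
Why: Directed ortho-metalation takes place at the C–H between the two methoxy groups, and the aryllithium 3 should displace the primary allylic bromide by SN2, since attack at the gem-dimethyl terminus is hindered.

**Step 2**
Reactants: 4 1,3-dimethoxy-2-(3-methylbut-2-en-1-yl)benzene
Product: 5 2-[3,5-dimethoxy-4-(3-methylbut-2-en-1-yl)phenyl]-4,4,5,5-tetramethyl-1,3,2-dioxaborolane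
Conditions: B2pin2 (1.0 equiv), [Ir(OMe)(cod)]2 (1.5 mol %), 4,4'-di-tert-butyl-2,2'-bipyridine (3 mol %), THF, 80 °C
Reagents that add atoms: bis(pinacolato)diboron, CC1(C)OB(OC1(C)C)B1OC(C)(C)C(C)(C)O1
Why: Iridium-catalysed aromatic C–H borylation is governed by sterics, and the C–H para to the prenyl group is the only one without an ortho substituent. A trisubstituted alkene is a poor substrate for the iridium boryl species.

**Step 3**
Reactants: 5 2-[3,5-dimethoxy-4-(3-methylbut-2-en-1-yl)phenyl]-4,4,5,5-tetramethyl-1,3,2-dioxaborolane
Product: 6 3,5-dimethoxy-4-(3-methylbut-2-en-1-yl)phenol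
Conditions: 30% aq H2O2, 2 M aq NaOH, THF, 0 °C → rt; then aq HCl to pH 5
Reagents that add atoms: hydrogen peroxide, OO
Why: Oxidation of an arylboronate by hydroperoxide proceeds by 1,2-aryl shift from boron to oxygen. Alkaline peroxide does not epoxidise an isolated electron-rich alkene, which is why a dioxirane-forming oxidant is avoided.

**Step 4**
Reactants: 6 3,5-dimethoxy-4-(3-methylbut-2-en-1-yl)phenol
Product: 7 6-hydroxy-2,4-dimethoxy-3-(3-methylbut-2-en-1-yl)benzaldehyde
Conditions: MgCl2 (1.5 equiv), Et3N (3.8 equiv), (CH2O)n (6 equiv), MeCN, reflux; 1 M aq HCl work-up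
Reagents that add atoms: formaldehyde (as paraformaldehyde), C=O
Why: In the Casnati–Skattebøl ortho-formylation the magnesium phenoxide delivers formaldehyde to the ortho carbon, and a second formaldehyde oxidises the benzylic alkoxide by hydride transfer. The two ortho positions of 6 are equivalent and the para position is blocked, so one aldehyde should form, and the conditions are not acidic enough to affect the prenyl group.

**Step 5**
Reactants: 7 6-hydroxy-2,4-dimethoxy-3-(3-methylbut-2-en-1-yl)benzaldehyde; 8 propane-1,3-dithiol
Product: 9 2-(1,3-dithian-2-yl)-3,5-dimethoxy-4-(3-methylbut-2-en-1-yl)phenol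
Conditions: 8 (1.2 equiv), BF3·OEt2 (0.3 equiv), CH2Cl2, −20 → 0 °C, N2
Reagents that add atoms: none
Why: Lewis-acid-catalysed dithioacetalisation of an aromatic aldehyde passes through a thionium ion that the electron-rich ring stabilises. A substoichiometric amount of Lewis acid at low temperature should leave the trisubstituted alkene unprotonated.

**Step 6**
Reactants: 9 2-(1,3-dithian-2-yl)-3,5-dimethoxy-4-(3-methylbut-2-en-1-yl)phenol
Product: 10 2-[2,4-dimethoxy-3-(3-methylbut-2-en-1-yl)-6-(triisopropylsilyloxy)phenyl]-1,3-dithiane
Conditions: TIPSCl (1.5 equiv), imidazole (3 equiv), DMAP (0.1 equiv), DMF, 40 °C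
Reagents that add atoms: triisopropylsilyl chloride, CC(C)[Si](Cl)(C(C)C)C(C)C
Why: This is a standard silylation of a phenol through the N-silylimidazolium species. The bulky triisopropylsilyl group is chosen because it resists attack by a neighbouring carbanion better than smaller silyl groups and comes off with fluoride under neutral conditions.

**Step 7**
Reactants: 11 2-chloro-1-(4-methoxyphenyl)ethanone
Product: 12 (1S)-2-chloro-1-(4-methoxyphenyl)ethanol
Conditions: Cp*RhCl[(R,R)-TsDPEN] (0.5 mol %), HCO2H/Et3N (5:2), EtOAc, rt
Reagents that add atoms: none
Why: In this Noyori-type asymmetric transfer hydrogenation, hydride and proton pass from the metal hydride and the ligand N–H through a six-membered transition state. The (R,R) ligand delivers hydride to the face that gives (R)-1-arylethanols from aryl methyl ketones, which is the (S) chlorohydrin here because CH2Cl outranks the aryl group.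

**Step 8**
Reactants: 12 (1S)-2-chloro-1-(4-methoxyphenyl)ethanol
Product: 13 (2S)-2-(4-methoxyphenyl)oxirane
Conditions: 2 M aq NaOH, i-PrOH, 0 °C → rt; short-path distillation or flash chromatography on Et3N-washed silica
Reagents that add atoms: none
Why: The alkoxide displaces chloride at the primary carbon in an intramolecular Williamson reaction, so the stereocentre is not a reaction site and stays (S). Basic, non-acidic handling is required because the anisyl epoxide ionises easily.

**Step 9**
Reactants: 10 2-[2,4-dimethoxy-3-(3-methylbut-2-en-1-yl)-6-(triisopropylsilyloxy)phenyl]-1,3-dithiane; 13 (2S)-2-(4-methoxyphenyl)oxirane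
Product: 15 (1R)-2-{2-[2,4-dimethoxy-3-(3-methylbut-2-en-1-yl)-6-(triisopropylsilyloxy)phenyl]-1,3-dithian-2-yl}-1-(4-methoxyphenyl)ethan-1-ol, via lithiated dithiane 14 (not isolated)
Conditions: n-BuLi (1.05 equiv), THF, −78 → −30 °C, 1.5 h; then 13 (1.3 equiv), −78 → 0 °C; sat. aq NH4Cl
Reagents that add atoms: none
Why: n-BuLi removes the dithiane C2–H of 10, which two sulfur atoms and the aryl group acidify, to give carbanion 14, an acyl anion equivalent for C4. Carbanion 14 attacks the CH2 terminus of 13 by SN2, forming C3–C4 and releasing the C2 alkoxide; the closest known reaction type is the Corey–Seebach alkylation of a 2-aryl-1,3-dithiane anion with a terminal epoxide. No ring is closed and no stereocentre is created, since the carbinol carbon is not a reaction site; the (S) arrangement of 13 is carried over and is named (R) in 15 only because the substituent priorities change. The selectivity needed is terminal over benzylic opening, and it should be secured by the size of the tertiary, doubly ortho-substituted carbanion and by the absence of any Lewis acid stronger than the lithium cation, so that the anisyl-stabilised carbon is not ionised. Deprotonation should be selective because the dithiane C–H is far more acidic than the ring C8–H or the prenyl CH2 and is removed at low temperature. A silyl shift from the neighbouring oxygen to the carbanion is held back by the bulk of the triisopropylsilyl group, by THF without a polar cosolvent and by temperatures at or below 0 °C. If the new alkoxide were to take the silyl group from the phenol oxygen, both silyl isomers would still converge at 17.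

**Step 10**
Reactants: 15 (1R)-2-{2-[2,4-dimethoxy-3-(3-methylbut-2-en-1-yl)-6-(triisopropylsilyloxy)phenyl]-1,3-dithian-2-yl}-1-(4-methoxyphenyl)ethan-1-ol
Product: 16 (1R)-3-[2,4-dimethoxy-3-(3-methylbut-2-en-1-yl)-6-(triisopropylsilyloxy)phenyl]-1-(4-methoxyphenyl)propan-1-ol
Conditions: Bu3SnH (4 equiv), AIBN (0.3 equiv, in portions), degassed toluene, 110 °C
Reagents that add atoms: none
Why: In this radical-chain desulfurisation the stannyl radical attacks sulfur, each benzylic C–S bond breaks to a stabilised benzylic radical, and this radical takes hydrogen from Bu3SnH. A trisubstituted alkene adds stannyl radicals only reversibly, and the silyl ether keeps the phenol from interfering with the chain.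

**Step 11**
Reactants: 16 (1R)-3-[2,4-dimethoxy-3-(3-methylbut-2-en-1-yl)-6-(triisopropylsilyloxy)phenyl]-1-(4-methoxyphenyl)propan-1-ol
Product: 17 2-[(3R)-3-hydroxy-3-(4-methoxyphenyl)propyl]-3,5-dimethoxy-4-(3-methylbut-2-en-1-yl)phenol
Conditions: TBAF (1.1 equiv), THF, 0 °C; sat. aq NH4Cl
Reagents that add atoms: none
Why: Fluoride cleaves the aryl silyl ether through a pentacoordinate silicate with phenoxide as a good leaving group. The conditions are neutral to weakly basic, so the anisyl carbinol keeps its configuration.

**Step 12**
Reactants: 17 2-[(3R)-3-hydroxy-3-(4-methoxyphenyl)propyl]-3,5-dimethoxy-4-(3-methylbut-2-en-1-yl)phenol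
Product: 18 (2S)-5,7-dimethoxy-2-(4-methoxyphenyl)-6-(3-methylbut-2-en-1-yl)-3,4-dihydro-2H-chromene
Conditions: PPh3 (1.5 equiv), DIAD (1.5 equiv), THF, 0 °C → rt
Reagents that add atoms: none
Why: In the intramolecular Mitsunobu etherification the secondary alcohol is activated as its alkoxyphosphonium ion and the phenoxide displaces it in a 6-exo-tet SN2 closure. Inversion at the carbinol carbon turns the (R) alcohol into the (2S) flavan.

## Compound list

1 | 1,3-dimethoxybenzene | COc1cccc(OC)c1 | starting material
2 | prenyl bromide (1-bromo-3-methylbut-2-ene) | CC(C)=CCBr | starting material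
3 | 2,6-dimethoxyphenyllithium | [Li]c1c(OC)cccc1OC | intermediate
4 | 1,3-dimethoxy-2-(3-methylbut-2-en-1-yl)benzene | COc1cccc(OC)c1CC=C(C)C | intermediate
5 | 2-[3,5-dimethoxy-4-(3-methylbut-2-en-1-yl)phenyl]-4,4,5,5-tetramethyl-1,3,2-dioxaborolane | COc1cc(B2OC(C)(C)C(C)(C)O2)cc(OC)c1CC=C(C)C | intermediate
6 | 3,5-dimethoxy-4-(3-methylbut-2-en-1-yl)phenol | COc1cc(O)cc(OC)c1CC=C(C)C | intermediate
7 | 6-hydroxy-2,4-dimethoxy-3-(3-methylbut-2-en-1-yl)benzaldehyde | COc1cc(O)c(C=O)c(OC)c1CC=C(C)C | intermediate
8 | propane-1,3-dithiol | SCCCS | starting material
9 | 2-(1,3-dithian-2-yl)-3,5-dimethoxy-4-(3-methylbut-2-en-1-yl)phenol | COc1cc(O)c(C2SCCCS2)c(OC)c1CC=C(C)C | intermediate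
10 | 2-[2,4-dimethoxy-3-(3-methylbut-2-en-1-yl)-6-(triisopropylsilyloxy)phenyl]-1,3-dithiane | COc1cc(O[Si](C(C)C)(C(C)C)C(C)C)c(C2SCCCS2)c(OC)c1CC=C(C)C | intermediate
11 | 2-chloro-1-(4-methoxyphenyl)ethanone | COc1ccc(C(=O)CCl)cc1 | starting material
12 | (1S)-2-chloro-1-(4-methoxyphenyl)ethanol | COc1ccc([C@H](O)CCl)cc1 | intermediate
13 | (2S)-2-(4-methoxyphenyl)oxirane | COc1ccc([C@H]2CO2)cc1 | intermediate
14 | 2-lithio-2-[2,4-dimethoxy-3-(3-methylbut-2-en-1-yl)-6-(triisopropylsilyloxy)phenyl]-1,3-dithiane | COc1cc(O[Si](C(C)C)(C(C)C)C(C)C)c(C2([Li])SCCCS2)c(OC)c1CC=C(C)C | intermediate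
15 | (1R)-2-{2-[2,4-dimethoxy-3-(3-methylbut-2-en-1-yl)-6-(triisopropylsilyloxy)phenyl]-1,3-dithian-2-yl}-1-(4-methoxyphenyl)ethan-1-ol | COc1ccc([C@@H](CC2(c3c(O[Si](C(C)C)(C(C)C)C(C)C)cc(OC)c(CC=C(C)C)c3OC)SCCCS2)O)cc1 | intermediate
16 | (1R)-3-[2,4-dimethoxy-3-(3-methylbut-2-en-1-yl)-6-(triisopropylsilyloxy)phenyl]-1-(4-methoxyphenyl)propan-1-ol | COc1ccc([C@@H](CCc2c(O[Si](C(C)C)(C(C)C)C(C)C)cc(OC)c(CC=C(C)C)c2OC)O)cc1 | intermediate
17 | 2-[(3R)-3-hydroxy-3-(4-methoxyphenyl)propyl]-3,5-dimethoxy-4-(3-methylbut-2-en-1-yl)phenol | COc1ccc([C@@H](CCc2c(O)cc(OC)c(CC=C(C)C)c2OC)O)cc1 | intermediate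
18 | (2S)-5,7-dimethoxy-2-(4-methoxyphenyl)-6-(3-methylbut-2-en-1-yl)-3,4-dihydro-2H-chromene | COc1ccc([C@@H]2CCc3c(cc(OC)c(CC=C(C)C)c3OC)O2)cc1 | target

## Step count and least certain steps

Total: 12 steps. Longest linear sequence: 10 steps (steps 1 to 6 and 9 to 12, from 1). The epoxide branch is 2 steps (steps 7 and 8).

**Step 9 (key step).** The tertiary carbanion flanked by two ortho oxygen substituents may open the epoxide slowly. Slower opening would give time for lithium-promoted rearrangement of the anisyl epoxide to the arylacetaldehyde, for opening at the benzylic carbon, or for migration of the silyl group from oxygen to the carbanion. The fallback sets out from aldehyde 7 and returns at 17. It gives up the polarity reversal and forms the C3–C4 bond by an aldol condensation. Claisen–Schmidt condensation of 7 with commercial 4'-methoxyacetophenone (KOH, EtOH, rt) should give (2E)-3-[6-hydroxy-2,4-dimethoxy-3-(3-methylbut-2-en-1-yl)phenyl]-1-(4-methoxyphenyl)prop-2-en-1-one F1. Conjugate reduction of the enone with [(Ph3P)CuH]6 in wet THF, which leaves the isolated alkene alone, should give 3-[6-hydroxy-2,4-dimethoxy-3-(3-methylbut-2-en-1-yl)phenyl]-1-(4-methoxyphenyl)propan-1-one F2. Asymmetric transfer hydrogenation of F2 with RuCl(p-cymene)[(R,R)-TsDPEN] in HCO2H/Et3N should give the (R) alcohol 17. The cost is that the stereocentre is then set late, on an electron-rich ketone that is reduced slowly.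

**Step 2.** The pinacolborane formed alongside 5 may hydroborate the prenyl alkene at the iridium centre, or the alkene may isomerise, and the electron-rich arene may borylate slowly. The fallback sets out from 1 and returns at 6. It places the oxygen before the alkene is present.
- Borylation of 1 under the same conditions should give 2-(3,5-dimethoxyphenyl)-4,4,5,5-tetramethyl-1,3,2-dioxaborolane F3.
- Oxidation with H2O2/NaOH should give 3,5-dimethoxyphenol F4, which is also available commercially.
- Silylation with TIPSCl and imidazole should give (3,5-dimethoxyphenoxy)triisopropylsilane F5.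
- n-BuLi in THF at 0 °C should deprotonate between the two methoxy groups, since the bulky silyloxy group directs poorly, to give [2,6-dimethoxy-4-(triisopropylsilyloxy)phenyl]lithium F6.
- Quenching with 2 should give [3,5-dimethoxy-4-(3-methylbut-2-en-1-yl)phenoxy]triisopropylsilane F7, and TBAF then frees 6.

**Step 10.** The chain may stall after the first C–S cleavage, because the second benzylic radical lacks sulfur stabilisation and the hindered radical abstracts hydrogen slowly. Stannyl radicals may also add to the alkene at the high temperature needed. The fallback sets out from 15 and returns at 16. It replaces the radical chain by reductive desulfurisation on a nickel surface: Ni2B generated from NiCl2·6H2O and NaBH4 in MeOH/THF at 0 °C, conditions under which a trisubstituted alkene is reduced only slowly. No new compound is formed on the way.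

**Step 12.** The alkoxyphosphonium ion may ionise at the anisyl carbon before the phenoxide attacks. This would lead to partial loss of configuration at C2 or to elimination to the styrene. The fallback sets out from 15 and returns at 18. It closes the ring while the dithiane is still in place, so that the geminal substitution at C4 brings the phenoxide and C2 together and speeds the SN2 closure; it cannot remove the intrinsic tendency to ionise.
- TBAF should convert 15 into 2-{2-[(2R)-2-hydroxy-2-(4-methoxyphenyl)ethyl]-1,3-dithian-2-yl}-3,5-dimethoxy-4-(3-methylbut-2-en-1-yl)phenol F8.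
- Mitsunobu closure (PPh3, DIAD, toluene, 0 °C) should give (2S)-5,7-dimethoxy-2-(4-methoxyphenyl)-6-(3-methylbut-2-en-1-yl)spiro[chromane-4,2'-[1,3]dithiane] F9.
- Bu3SnH/AIBN should then remove the sulfur to give 18.

## Further compounds

F1 | step 9 | (2E)-3-[6-hydroxy-2,4-dimethoxy-3-(3-methylbut-2-en-1-yl)phenyl]-1-(4-methoxyphenyl)prop-2-en-1-one | COc1ccc(C(=O)/C=C/c2c(O)cc(OC)c(CC=C(C)C)c2OC)cc1
F2 | step 9 | 3-[6-hydroxy-2,4-dimethoxy-3-(3-methylbut-2-en-1-yl)phenyl]-1-(4-methoxyphenyl)propan-1-one | COc1ccc(C(=O)CCc2c(O)cc(OC)c(CC=C(C)C)c2OC)cc1
F3 | step 2 | 2-(3,5-dimethoxyphenyl)-4,4,5,5-tetramethyl-1,3,2-dioxaborolane | COc1cc(OC)cc(B2OC(C)(C)C(C)(C)O2)c1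
F4 | step 2 | 3,5-dimethoxyphenol | COc1cc(O)cc(OC)c1
F5 | step 2 | (3,5-dimethoxyphenoxy)triisopropylsilane | COc1cc(OC)cc(O[Si](C(C)C)(C(C)C)C(C)C)c1
F6 | step 2 | [2,6-dimethoxy-4-(triisopropylsilyloxy)phenyl]lithium | [Li]c1c(OC)cc(O[Si](C(C)C)(C(C)C)C(C)C)cc1OC
F7 | step 2 | [3,5-dimethoxy-4-(3-methylbut-2-en-1-yl)phenoxy]triisopropylsilane | COc1cc(O[Si](C(C)C)(C(C)C)C(C)C)cc(OC)c1CC=C(C)C
F0 | step 10 | none | none
F8 | step 12 | 2-{2-[(2R)-2-hydroxy-2-(4-methoxyphenyl)ethyl]-1,3-dithian-2-yl}-3,5-dimethoxy-4-(3-methylbut-2-en-1-yl)phenol | COc1ccc([C@@H](CC2(c3c(O)cc(OC)c(CC=C(C)C)c3OC)SCCCS2)O)cc1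
F9 | step 12 | (2S)-5,7-dimethoxy-2-(4-methoxyphenyl)-6-(3-methylbut-2-en-1-yl)spiro[chromane-4,2'-[1,3]dithiane] | COc1ccc([C@@H]2CC3(SCCCS3)c3c(cc(OC)c(CC=C(C)C)c3OC)O2)cc1
A1 | alternative 1 | 2-[(3R)-3-(tert-butyldimethylsilyloxy)-3-(4-methoxyphenyl)propyl]-3,5-dimethoxy-4-(3-methylbut-2-en-1-yl)phenol | COc1ccc([C@@H](CCc2c(O)cc(OC)c(CC=C(C)C)c2OC)O[Si](C)(C)C(C)(C)C)cc1
A2 | alternative 1 | 3-methoxy-2-(3-methylbut-2-en-1-yl)cyclobut-2-en-1-one | COC1=C(CC=C(C)C)C(=O)C1
A3 | alternative 1 | tert-butyl{[(1R)-5-methoxy-1-(4-methoxyphenyl)pent-4-yn-1-yl]oxy}dimethylsilane | COC#CCC[C@@H](O[Si](C)(C)C(C)(C)C)c1ccc(OC)cc1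
A4 | alternative 2 | (2S)-6-prenylnaringenin | Oc1ccc([C@@H]2CC(=O)c3c(cc(O)c(CC=C(C)C)c3O)O2)cc1
A5 | alternative 2 | (2S)-naringenin | Oc1ccc([C@@H]2CC(=O)c3c(cc(O)cc3O)O2)cc1
A6 | alternative 2 | dimethylallyl diphosphate | CC(C)=CCOP(=O)(O)OP(=O)(O)O
A7 | alternative 3 | (2S)-5,7,4'-trimethoxy-6-prenylflavanone | COc1ccc([C@@H]2CC(=O)c3c(cc(OC)c(CC=C(C)C)c3OC)O2)cc1
A8 | alternative 3 | 3,5-dimethoxy-4-(3-methylbut-2-en-1-yl)-2-(trimethylsilyl)phenyl trifluoromethanesulfonate | COc1cc(OS(=O)(=O)C(F)(F)F)c([Si](C)(C)C)c(OC)c1CC=C(C)C
A9 | alternative 3 | methyl (3S)-3-hydroxy-3-(4-methoxyphenyl)propanoate | COc1ccc([C@@H](O)CC(=O)OC)cc1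
A10 | alternative 3 | 1,2-didehydro-3,5-dimethoxy-4-(3-methylbut-2-en-1-yl)benzene | COC1=C(CC=C(C)C)C(OC)=CC#C1
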